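The route rests on one disconnection, the O–C6 bond of the oxolane (O, C3, C4, C5, C6). C7, the future CBr carbon, is an exocyclic substituent on C6, the ring carbon bonded to oxygen, so the ring can be stored as a dihydropyran in which oxygen is bonded to C7 and C6=C7 is an enol ether. A trivalent iodine oxidant in methanol then moves the ring oxygen from C7 to C6: one operation makes the oxolane, releases C7 as a ketal-masked acetyl arm and sets the C6 stereocentre. The precursor is (2S,3S)-3-chloro-2-ethynyl-2,6-dimethyl-3,4-dihydro-2H-pyran, built with chlorine already in place by Sharpless epoxidation and chloride opening.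

Key step: step 12

Remark: atoms are numbered along the carbon chain of the target (C1 = CHBr, C2 = second vinyl carbon, C3 = quaternary ring carbon with methyl C10, C4 = ring CHCl, C5 = ring CH2, C6 = ring CH, C7 = CBr with methyl C9, C8 = CH2Cl); all starting materials and reagents are assumed to be purchasable, and the ketal carbon of adduct 17 is left unassigned because it is lost in the same step.

Step 1
Reactants: 1 ethyl levulinate (ethyl 4-oxopentanoate)
Product: 2 ethyl 3-(2-methyl-1,3-dioxolan-2-yl)propanoate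
Conditions: HOCH2CH2OH, p-TsOH·H2O (cat.), PhMe, reflux, azeotropic removal of water
Reagents that add atoms: ethylene glycol, OCCO
Why: Acid-catalysed ketalisation converts only the ketone, so C7 is masked as a dioxolane that tolerates the hydride, base and titanium reagents of the next five steps.

Step 2
Reactants: 2 ethyl 3-(2-methyl-1,3-dioxolan-2-yl)propanoate
Product: 3 3-(2-methyl-1,3-dioxolan-2-yl)propanal
Conditions: i-Bu2AlH (1.05 equiv), CH2Cl2, −78 °C; then MeOH, aqueous potassium sodium tartrate
Reagents that add atoms: none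
Why: Partial ester reduction with i-Bu2AlH at −78 °C stops at the aluminium hemiacetal, which collapses to the aldehyde (C4) only on work-up.

Step 3
Reactants: 3 3-(2-methyl-1,3-dioxolan-2-yl)propanal; 4 ethyl 2-[bis(2,2,2-trifluoroethoxy)phosphoryl]propanoate
Product: 5 ethyl (2Z)-2-methyl-5-(2-methyl-1,3-dioxolan-2-yl)pent-2-enoate
Conditions: KN(SiMe3)2, 18-crown-6, THF, −78 °C
Reagents that add atoms: none
Why: Still–Gennari olefination with the bis(trifluoroethyl) phosphonate and a dissociated potassium counter-ion gives the kinetic Z-trisubstituted enoate, which places C5 cis to C2 as the later epoxide opening requires.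

Step 4
Reactants: 5 ethyl (2Z)-2-methyl-5-(2-methyl-1,3-dioxolan-2-yl)pent-2-enoate
Product: 6 (2Z)-2-methyl-5-(2-methyl-1,3-dioxolan-2-yl)pent-2-en-1-ol
Conditions: i-Bu2AlH (2.2 equiv), CH2Cl2, −78 → 0 °C
Reagents that add atoms: none
Why: 1,2-Reduction of the unsaturated ester with excess i-Bu2AlH gives the allylic alcohol and leaves the alkene geometry and the ketal alone.

Step 5
Reactants: 6 (2Z)-2-methyl-5-(2-methyl-1,3-dioxolan-2-yl)pent-2-en-1-ol
Product: 7 [(2S,3R)-2-methyl-3-[2-(2-methyl-1,3-dioxolan-2-yl)ethyl]oxiran-2-yl]methanol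
Conditions: Ti(OiPr)4 (0.2 equiv), L-(+)-diethyl tartrate (0.24 equiv), t-BuOOH, 4 Å MS, CH2Cl2, −20 °C
Reagents that add atoms: tert-butyl hydroperoxide, CC(C)(C)OO
Why: Sharpless asymmetric epoxidation: the catalyst formed from Ti(OiPr)4 and L-(+)-diethyl tartrate delivers oxygen to the same face of any primary allylic alcohol (the face that gives 2S epoxy alcohols), so C3 is set as S and C4 as R in a cis-disposed epoxide.

Step 6
Reactants: 7 [(2S,3R)-2-methyl-3-[2-(2-methyl-1,3-dioxolan-2-yl)ethyl]oxiran-2-yl]methanol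
Product: 8 (2S,3S)-3-chloro-2-methyl-5-(2-methyl-1,3-dioxolan-2-yl)pentane-1,2-diol
Conditions: ClTi(OiPr)3 (1.5 equiv), CH2Cl2, 0 °C → rt; aqueous tartaric acid
Reagents that add atoms: chlorotitanium triisopropoxide, CC(C)O[Ti](Cl)(OC(C)C)OC(C)C
Why: Titanium-assisted opening of a 2,3-epoxy alcohol: titanium bound to the C2 alkoxide activates the epoxide and passes chloride to the distal, less hindered C4 with inversion (C4 becomes S), while the quaternary C3 keeps its configuration and becomes the tertiary alcohol.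

Step 7
Reactants: 8 (2S,3S)-3-chloro-2-methyl-5-(2-methyl-1,3-dioxolan-2-yl)pentane-1,2-diol
Product: 9 (2S,3S)-1-[(tert-butyldiphenylsilyl)oxy]-3-chloro-2-methyl-5-(2-methyl-1,3-dioxolan-2-yl)pentan-2-ol
Conditions: t-BuPh2SiCl, imidazole, CH2Cl2, 0 °C
Reagents that add atoms: tert-butyl(chloro)diphenylsilane, CC(C)(C)[Si](Cl)(c1ccccc1)c1ccccc1
Why: Selective silylation of the primary alcohol (the tertiary one is too hindered for the bulky silyl chloride) keeps the 1,2-diol from closing a bicyclic ketal onto C7 in the next step.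

Step 8
Reactants: 9 (2S,3S)-1-[(tert-butyldiphenylsilyl)oxy]-3-chloro-2-methyl-5-(2-methyl-1,3-dioxolan-2-yl)pentan-2-ol
Product: 11 tert-butyl{[(2S,3S)-3-chloro-2,6-dimethyl-3,4-dihydro-2H-pyran-2-yl]methoxy}diphenylsilane, via hydroxy ketone 10 (not isolated)
Conditions: PPTS, acetone/H2O (10:1), 50 °C; then PPTS (cat.), PhH, reflux, azeotropic removal of water
Reagents that add atoms: none
Why: Acid hydrolysis of the dioxolane and acid-catalysed cyclodehydration: the tertiary hydroxyl adds to the freed C7 ketone to give a six-membered hemiketal that loses water to the more substituted, endocyclic enol ether, with C3 and C4 untouched.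

Step 9
Reactants: 11 tert-butyl{[(2S,3S)-3-chloro-2,6-dimethyl-3,4-dihydro-2H-pyran-2-yl]methoxy}diphenylsilane
Product: 12 [(2S,3S)-3-chloro-2,6-dimethyl-3,4-dihydro-2H-pyran-2-yl]methanol
Conditions: Bu4NF, THF, 0 °C → rt
Reagents that add atoms: none
Why: Fluoride-induced desilylation is driven by the strong Si–F bond and is compatible with the enol ether and with the secondary chloride, whose equatorial position disfavours E2 loss of HCl.

Step 10
Reactants: 12 [(2S,3S)-3-chloro-2,6-dimethyl-3,4-dihydro-2H-pyran-2-yl]methanol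
Product: 13 (2S,3S)-3-chloro-2,6-dimethyl-3,4-dihydro-2H-pyran-2-carbaldehyde
Conditions: Pr4N[RuO4] (5 mol %), NMO, 4 Å MS, CH2Cl2, rt
Reagents that add atoms: none
Why: Ley–Griffith oxidation with catalytic Pr4N[RuO4] and NMO is neutral and non-electrophilic, so the primary alcohol is oxidised to the aldehyde without attacking the acid- and electrophile-sensitive enol ether.

Step 11
Reactants: 13 (2S,3S)-3-chloro-2,6-dimethyl-3,4-dihydro-2H-pyran-2-carbaldehyde; 14 dimethyl (1-diazo-2-oxopropyl)phosphonate
Product: 15 (2S,3S)-3-chloro-2-ethynyl-2,6-dimethyl-3,4-dihydro-2H-pyran (chlorine cis to ethynyl)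
Conditions: K2CO3, MeOH, 0 °C → rt
Reagents that add atoms: none
Why: Seyferth–Gilbert homologation with the Ohira–Bestmann reagent: methoxide cleaves the acetyl group of 14, the diazomethylphosphonate anion adds to the non-enolisable aldehyde, and cycloelimination and loss of N2 give a carbene whose 1,2-hydrogen shift furnishes the terminal alkyne (C1) without touching C3 or C4.

Step 12
Reactants: 15 (2S,3S)-3-chloro-2-ethynyl-2,6-dimethyl-3,4-dihydro-2H-pyran; 16 methanol
Product: 18 (2S,3S,5S)-3-chloro-5-(1,1-dimethoxyethyl)-2-ethynyl-2-methyloxolane, via iodanyl methoxy adduct 17 (not isolated)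
Conditions: PhI(OH)OTs (1.05 equiv), MeOH (reactant and cosolvent)/CH2Cl2, 3 Å MS, −40 → 0 °C, 15 added slowly to the oxidant; then NaHCO3
Reagents that add atoms: methanol, CO
Why: Electrophilic iodine adds to C6, the nucleophilic carbon of the enol ether, and one methanol traps the oxocarbenium ion left at C7 to give 17; once its C6–I bond is equatorial and anti to the endocyclic C7–O bond, the ring oxygen pushes iodobenzene out from the rear through a three-membered oxonium ion, whose C7–O bond then breaks to a methoxy-stabilised cation that takes up a second methanol from the solvent. The closest known reaction type is the oxidative ring contraction of cyclic enol ethers and glycals to 2-acyl- or 2-formyl-oxolane acetals by trivalent iodine or trivalent thallium oxidants. The oxolane (O, C3, C4, C5, C6) is closed by this invertive intramolecular displacement at C6 (3-exo-tet to the bridged oxonium ion, then cleavage of its bond to C7), that is by contraction of the six-membered ring and not by cyclisation of a chain. The one new stereocentre, C6, is controlled by the face that iodine takes: inversion puts the new C6–O bond opposite to iodine and leaves the C7 arm on the side iodine occupied, so iodine cis to chlorine and ethynyl leads to the (5S) product in which chlorine, ethynyl and the ketal arm are all cis. The step therefore needs the iodane on the chlorine/ethynyl face of C6, and what the substrate offers is that only this adduct reaches the reactive alignment in a chair with chlorine and the C10 methyl equatorial and just the slim ethynyl group axial, whereas the epimeric adduct must turn chlorine and the C10 methyl axial, the latter clashing 1,3-diaxially with a substituent on C7, and is expected to shift more slowly or to revert. Chemoselectivity rests on the enol ether being far more electron-rich than the terminal alkyne, and C6 stays correctable later because it becomes α to a ketone.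

Step 13
Reactants: 18 (2S,3S,5S)-3-chloro-5-(1,1-dimethoxyethyl)-2-ethynyl-2-methyloxolane
Product: 20 (2S,3S,5S)-2-[(E)-2-bromoethenyl]-3-chloro-5-(1,1-dimethoxyethyl)-2-methyloxolane, via alkenyl Cp2ZrCl complex 19 (not isolated)
Conditions: Cp2Zr(H)Cl (1.5 equiv), THF, rt; then NBS, 0 °C
Reagents that add atoms: N-bromosuccinimide, O=C1CCC(=O)N1Br
Why: Hydrozirconation and bromodezirconation: Cp2Zr(H)Cl adds syn across the terminal alkyne with zirconium on C1 and NBS cleaves the C–Zr bond with retention to give the E-bromoalkene, while the ketal shields C7 from the hydride and no acidic alkyne hydrogen is left for the organolithium step.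

Step 14
Reactants: 20 (2S,3S,5S)-2-[(E)-2-bromoethenyl]-3-chloro-5-(1,1-dimethoxyethyl)-2-methyloxolane
Product: 21 1-[(2S,4S,5S)-5-[(E)-2-bromoethenyl]-4-chloro-5-methyloxolan-2-yl]ethan-1-one
Conditions: 1 M aqueous HCl, THF, rt
Reagents that add atoms: water, O
Why: Acid-catalysed ketal hydrolysis frees the methyl ketone under conditions too mild to enolise C6 or to ionise the tertiary allylic ether at C3.

Step 15
Reactants: 21 1-[(2S,4S,5S)-5-[(E)-2-bromoethenyl]-4-chloro-5-methyloxolan-2-yl]ethan-1-one; 22 chloroiodomethane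
Product: 24 (2S,3S,5S)-2-[(E)-2-bromoethenyl]-3-chloro-2-methyl-5-[(2S)-2-methyloxiran-2-yl]oxolane, via lithium chlorohydrin alkoxide 23 (not isolated)
Conditions: ICH2Cl, MeLi·LiBr, THF/Et2O, −78 °C → rt
Reagents that add atoms: none
Why: Carbenoid addition and intramolecular Williamson closure: chloromethyllithium from iodine–lithium exchange adds to the ketone held in a lithium chelate between the carbonyl oxygen and the ring oxygen on C6, so the CH2Cl group (C8) enters from the side of the C6 hydrogen, and the β-chloro alkoxide 23 closes on warming to the (2S)-oxirane.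

Step 16
Reactants: 24 (2S,3S,5S)-2-[(E)-2-bromoethenyl]-3-chloro-2-methyl-5-[(2S)-2-methyloxiran-2-yl]oxolane
Product: 25 (2R)-2-bromo-2-[(2S,4S,5S)-5-[(E)-2-bromoethenyl]-4-chloro-5-methyloxolan-2-yl]propan-1-ol
Conditions: HBr (anhydrous, 1.1 equiv), CH2Cl2, −78 °C
Reagents that add atoms: hydrogen bromide, Br
Why: Acid-promoted halide opening of a 2,2-disubstituted epoxide: bromide attacks the protonated epoxide at the tertiary carbon C7, which carries most of the positive charge, from the rear, so C7 is inverted into the spatial arrangement of the target and C8 is left as the primary alcohol.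

Step 17
Reactants: 25 (2R)-2-bromo-2-[(2S,4S,5S)-5-[(E)-2-bromoethenyl]-4-chloro-5-methyloxolan-2-yl]propan-1-ol
Product: 27 (2S,3S,5S)-5-[(2S)-2-bromo-1-chloropropan-2-yl]-2-[(E)-2-bromoethenyl]-3-chloro-2-methyloxolane, via primary triflate 26 (not isolated)
Conditions: Tf2O, 2,6-lutidine, CH2Cl2, −78 °C; then Bu4NCl (5 equiv), −78 → −20 °C
Reagents that add atoms: tetrabutylammonium chloride, CCCC[N+](CCCC)(CCCC)CCCC.[Cl-]
Why: SN2 displacement of a primary triflate by chloride: the very reactive sulfonate is made at −78 °C and met at once by excess soluble chloride so that direct substitution at C8 outpaces bridging by the neighbouring bromine, and C7 is not touched.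

Compound list

1 | ethyl levulinate (ethyl 4-oxopentanoate) | CCOC(=O)CCC(C)=O | starting material
2 | ethyl 3-(2-methyl-1,3-dioxolan-2-yl)propanoate | CCOC(=O)CCC1(C)OCCO1 | intermediate
3 | 3-(2-methyl-1,3-dioxolan-2-yl)propanal | O=CCCC1(C)OCCO1 | intermediate
4 | ethyl 2-[bis(2,2,2-trifluoroethoxy)phosphoryl]propanoate | CCOC(=O)C(C)P(=O)(OCC(F)(F)F)OCC(F)(F)F | starting material
5 | ethyl (2Z)-2-methyl-5-(2-methyl-1,3-dioxolan-2-yl)pent-2-enoate | CCOC(=O)/C(C)=C\CCC1(C)OCCO1 | intermediate
6 | (2Z)-2-methyl-5-(2-methyl-1,3-dioxolan-2-yl)pent-2-en-1-ol | OC/C(C)=C\CCC1(C)OCCO1 | intermediate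
7 | [(2S,3R)-2-methyl-3-[2-(2-methyl-1,3-dioxolan-2-yl)ethyl]oxiran-2-yl]methanol | CC1(CC[C@H]2O[C@@]2(C)CO)OCCO1 | intermediate
8 | (2S,3S)-3-chloro-2-methyl-5-(2-methyl-1,3-dioxolan-2-yl)pentane-1,2-diol | CC1(CC[C@H](Cl)[C@@](C)(O)CO)OCCO1 | intermediate
9 | (2S,3S)-1-[(tert-butyldiphenylsilyl)oxy]-3-chloro-2-methyl-5-(2-methyl-1,3-dioxolan-2-yl)pentan-2-ol | CC1(CC[C@H](Cl)[C@@](C)(O)CO[Si](c2ccccc2)(c2ccccc2)C(C)(C)C)OCCO1 | intermediate
10 | (5S,6S)-7-[(tert-butyldiphenylsilyl)oxy]-5-chloro-6-hydroxy-6-methylheptan-2-one (hydroxy ketone, not isolated) | CC(=O)CC[C@H](Cl)[C@@](C)(O)CO[Si](c1ccccc1)(c1ccccc1)C(C)(C)C | intermediate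
11 | tert-butyl{[(2S,3S)-3-chloro-2,6-dimethyl-3,4-dihydro-2H-pyran-2-yl]methoxy}diphenylsilane | CC1=CC[C@H](Cl)[C@](C)(CO[Si](c2ccccc2)(c2ccccc2)C(C)(C)C)O1 | intermediate
12 | [(2S,3S)-3-chloro-2,6-dimethyl-3,4-dihydro-2H-pyran-2-yl]methanol | CC1=CC[C@H](Cl)[C@](C)(CO)O1 | intermediate
13 | (2S,3S)-3-chloro-2,6-dimethyl-3,4-dihydro-2H-pyran-2-carbaldehyde | CC1=CC[C@H](Cl)[C@](C)(C=O)O1 | intermediate
14 | dimethyl (1-diazo-2-oxopropyl)phosphonate | COP(=O)(OC)C(=[N+]=[N-])C(C)=O | starting material
15 | (2S,3S)-3-chloro-2-ethynyl-2,6-dimethyl-3,4-dihydro-2H-pyran, chlorine cis to ethynyl | CC1=CC[C@H](Cl)[C@](C)(C#C)O1 | intermediate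
16 | methanol | CO | starting material
17 | (3R,5S,6S)-5-chloro-6-ethynyl-2-methoxy-2,6-dimethyl-3-[phenyl(tosyloxy)iodanyl]oxane, iodanyl group cis to chlorine and ethynyl, ketal carbon unassigned (iodanyl methoxy adduct, not isolated) | COC1(C)O[C@@](C)(C#C)[C@@H](Cl)C[C@H]1[I](c2ccccc2)OS(=O)(=O)c2ccc(C)cc2 | intermediate
18 | (2S,3S,5S)-3-chloro-5-(1,1-dimethoxyethyl)-2-ethynyl-2-methyloxolane, chlorine, ethynyl and ketal arm all cis | CC(OC)(OC)[C@@H]1C[C@H](Cl)[C@](C)(C#C)O1 | intermediate
19 | chloro{(E)-2-[(2S,3S,5S)-3-chloro-5-(1,1-dimethoxyethyl)-2-methyloxolan-2-yl]ethenyl}bis(cyclopentadienyl)zirconium (alkenyl Cp2ZrCl complex, not isolated) | CC(OC)(OC)[C@@H]1C[C@H](Cl)[C@](C)(/C=C/[Zr](Cl)(C2C=CC=C2)C2C=CC=C2)O1 | intermediate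
20 | (2S,3S,5S)-2-[(E)-2-bromoethenyl]-3-chloro-5-(1,1-dimethoxyethyl)-2-methyloxolane | CC(OC)(OC)[C@@H]1C[C@H](Cl)[C@](C)(/C=C/Br)O1 | intermediate
21 | 1-[(2S,4S,5S)-5-[(E)-2-bromoethenyl]-4-chloro-5-methyloxolan-2-yl]ethan-1-one | CC(=O)[C@@H]1C[C@H](Cl)[C@](C)(/C=C/Br)O1 | intermediate
22 | chloroiodomethane | ClCI | starting material
23 | lithium (2R)-2-[(2S,4S,5S)-5-[(E)-2-bromoethenyl]-4-chloro-5-methyloxolan-2-yl]-1-chloropropan-2-olate (lithium chlorohydrin alkoxide, not isolated) | [Li+].C[C@]([O-])(CCl)[C@@H]1C[C@H](Cl)[C@](C)(/C=C/Br)O1 | intermediate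
24 | (2S,3S,5S)-2-[(E)-2-bromoethenyl]-3-chloro-2-methyl-5-[(2S)-2-methyloxiran-2-yl]oxolane | C[C@]1(CO1)[C@@H]2C[C@H](Cl)[C@](C)(/C=C/Br)O2 | intermediate
25 | (2R)-2-bromo-2-[(2S,4S,5S)-5-[(E)-2-bromoethenyl]-4-chloro-5-methyloxolan-2-yl]propan-1-ol | C[C@@](Br)(CO)[C@@H]1C[C@H](Cl)[C@](C)(/C=C/Br)O1 | intermediate
26 | (2R)-2-bromo-2-[(2S,4S,5S)-5-[(E)-2-bromoethenyl]-4-chloro-5-methyloxolan-2-yl]propyl trifluoromethanesulfonate (primary triflate, not isolated) | C[C@@](Br)(COS(=O)(=O)C(F)(F)F)[C@@H]1C[C@H](Cl)[C@](C)(/C=C/Br)O1 | intermediate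
27 | (2S,3S,5S)-5-[(2S)-2-bromo-1-chloropropan-2-yl]-2-[(E)-2-bromoethenyl]-3-chloro-2-methyloxolane | C[C@@](Br)(CCl)[C@@H]1C[C@H](Cl)[C@](C)(/C=C/Br)O1 | target

Total step count: 17. Longest linear sequence: 17 steps, from ethyl levulinate 1 to the target 27.

Steps most likely to fail

Step 12. The addition of the iodane to C6 may show poor facial selectivity: approach trans to chlorine is the stereoelectronically easier, axial one, and it would place the C7 arm on the methyl face. Acid-catalysed methanol addition to the enol ether and α-methoxylation may also take material. The fallback secures C6 by thermodynamic control and sets out from 15. The oxidation is run as before and the C6-epimeric ketal (2S,3S,5R)-3-chloro-5-(1,1-dimethoxyethyl)-2-ethynyl-2-methyloxolane F1, alone or mixed with 18, is hydrolysed with 1 M aqueous HCl in THF to the ethynyl ketone 1-[(2R,4S,5S)-4-chloro-5-ethynyl-5-methyloxolan-2-yl]ethan-1-one F2. DBU in CH2Cl2 should equilibrate C6 through the enol toward 1-[(2S,4S,5S)-4-chloro-5-ethynyl-5-methyloxolan-2-yl]ethan-1-one F3, whose acetyl group lies cis to the slim ethynyl group and to chlorine and not cis to the C10 methyl. Re-ketalisation (MeOH, HC(OMe)3, PPTS) comes back to the route at 18.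

Step 17. During departure of the triflate the neighbouring bromine may bridge C7 and C8; chloride could then enter at C7 and the two halogens would be exchanged between C7 and C8. The fallback introduces chlorine first and bromine last and sets out from 21. Kinetic enolisation on the methyl side (LiN(SiMe3)2, Me3SiCl, THF, −78 °C) gives the silyl enol ether trimethyl({1-[(2S,4S,5S)-5-[(E)-2-bromoethenyl]-4-chloro-5-methyloxolan-2-yl]ethenyl}oxy)silane F4. NCS converts it into the chloromethyl ketone 2-chloro-1-[(2S,4S,5S)-5-[(E)-2-bromoethenyl]-4-chloro-5-methyloxolan-2-yl]ethan-1-one F5, in which the former C9 methyl has become C8. Chelation-controlled addition of MeMgBr (CH2Cl2/Et2O, −78 °C) should give the tertiary chlorohydrin (2S)-2-[(2S,4S,5S)-5-[(E)-2-bromoethenyl]-4-chloro-5-methyloxolan-2-yl]-1-chloropropan-2-ol F6, with the hydroxyl where bromine must stand. HBr in CH2Cl2 would then replace the tertiary hydroxyl with retention, through a bridged chloronium ion that bromide opens at the tertiary carbon. This is the least certain operation of the variant and comes back to the route at 27.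

Step 16. Bromide may attack the unhindered primary carbon C8, because C7 is deactivated by the oxygen on C6, or the ring oxygen may take part and cause retention or ring enlargement. The fallback makes the C7–Br bond with electrophilic bromine and sets out from 21. A Wittig reaction with Ph3P=CHOMe gives the enol ether (2S,3S,5S)-2-[(E)-2-bromoethenyl]-3-chloro-5-(1-methoxyprop-1-en-2-yl)-2-methyloxolane F7 as a mixture of alkene isomers. NBS in wet THF adds bromine to the nucleophilic carbon C7 and gives the α-bromo aldehyde (2S)-2-bromo-2-[(2S,4S,5S)-5-[(E)-2-bromoethenyl]-4-chloro-5-methyloxolan-2-yl]propanal F8. NaBH4 at −78 °C comes back to the route at 25. In this variant the C7 configuration rests on substrate control, and the C7 epimers would have to be separated.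

Further compounds
F1 | step 12 | (2S,3S,5R)-3-chloro-5-(1,1-dimethoxyethyl)-2-ethynyl-2-methyloxolane | CC(OC)(OC)[C@H]1C[C@H](Cl)[C@](C)(C#C)O1
F2 | step 12 | 1-[(2R,4S,5S)-4-chloro-5-ethynyl-5-methyloxolan-2-yl]ethan-1-one | CC(=O)[C@H]1C[C@H](Cl)[C@](C)(C#C)O1
F3 | step 12 | 1-[(2S,4S,5S)-4-chloro-5-ethynyl-5-methyloxolan-2-yl]ethan-1-one | CC(=O)[C@@H]1C[C@H](Cl)[C@](C)(C#C)O1
F4 | step 17 | trimethyl({1-[(2S,4S,5S)-5-[(E)-2-bromoethenyl]-4-chloro-5-methyloxolan-2-yl]ethenyl}oxy)silane | C=C(O[Si](C)(C)C)[C@@H]1C[C@H](Cl)[C@](C)(/C=C/Br)O1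
F5 | step 17 | 2-chloro-1-[(2S,4S,5S)-5-[(E)-2-bromoethenyl]-4-chloro-5-methyloxolan-2-yl]ethan-1-one | ClCC(=O)[C@@H]1C[C@H](Cl)[C@](C)(/C=C/Br)O1
F6 | step 17 | (2S)-2-[(2S,4S,5S)-5-[(E)-2-bromoethenyl]-4-chloro-5-methyloxolan-2-yl]-1-chloropropan-2-ol | C[C@@](O)(CCl)[C@@H]1C[C@H](Cl)[C@](C)(/C=C/Br)O1
F7 | step 16 | (2S,3S,5S)-2-[(E)-2-bromoethenyl]-3-chloro-5-(1-methoxyprop-1-en-2-yl)-2-methyloxolane | COC=C(C)[C@@H]1C[C@H](Cl)[C@](C)(/C=C/Br)O1
F8 | step 16 | (2S)-2-bromo-2-[(2S,4S,5S)-5-[(E)-2-bromoethenyl]-4-chloro-5-methyloxolan-2-yl]propanal | C[C@@](Br)(C=O)[C@@H]1C[C@H](Cl)[C@](C)(/C=C/Br)O1
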